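(The earlier runs and the new flask are calculated with constants of no real substance; noise was put on by code.)

The one constant I can read from these runs is a clock constant. I assume one partner per substrate and a rate proportional to c(free catalyst), c(partner) and c(substrates). The clock Θ is then the natural logarithm of the fraction of partner left over the fraction of substrates left (the integrated second-order law), and I assume that at a fixed time it grows in proportion to c(free catalyst).

| setting | north | west | flask |
|---|---|---|---|
| left-handed substrate | 10 mM | 10 mM | 10 mM |
| right-handed substrate | 10 mM | 10 mM | 10 mM |
| partner | 30 mM | 30 mM | 30.0 mM |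
| free catalyst | 10 µM | 10 µM | 10 µM |
| racemization catalyst | 67 µM | 150 µM | 100 µM |
| remark | run made earlier | run made earlier |  |
| time |  |  | 4.0 h |

| run | time / h | left-handed product / % | right-handed product / % |
|---|---|---|---|
| north | 0.333 | 12.2 | 10.4 |
| north | 0.667 | 19.2 | 17.5 |
| north | 1.00 | 21.9 | 21.6 |
| north | 2.00 | 33.9 | 32.1 |
| north | 4.00 | 39.6 | 38.4 |
| west | 0.333 | 11.8 | 8.6 |
| west | 1.00 | 25.1 | 22.3 |
| west | 2.00 | 32.1 | 30.9 |
| west | 3.00 | 35.2 | 36.1 |
| west | 4.00 | 39.7 | 40.1 |

(standard deviation of a reading: 1 percentage point)

- excess of left-handed product over right-handed product in the product at 12 min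
- excess of left-handed product over right-handed product in the product at 4.0 h
- part of the left-handed substrate and right-handed substrate charged together that has reacted at 4.0 h

- free catalyst is single-handed; left-handed substrate and right-handed substrate are mirror images of each other, charged as a racemate, each of them at the stated concentration
- an excess is the difference of the two amounts in percent of their sum
- an excess is below zero if the other one leads

1. Ceiling. The partner charge of 30.0 mM exceeds the 0.0200 M of substrates together, a ratio of 0.667 substrates to partner. The substrates are therefore the limiting reagent, and their complete conversion is a ceiling, not a forecast of the end state.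

2. Bound from above. Pooled north and west readings give 21.5% conversion at 0.333 h, a clock pace of 0.262 h⁻¹. Held to 4.0 h, that pace gives 84.8%.

3. Bound from below. The racemization catalyst in the flask lies between north and west, so I bracket the conversion by their readings at 4.0 h, 78.0% and 79.8%.

4. Commitment. Pooled, these give 78.9%, so Θ reads 0.809. Its average pace of 0.202 h⁻¹ is slower than the early pace. The clock constant κ, Θ at 4.0 h per free catalyst charged, reads 80.9 mM⁻¹. Θ sums both substrates and carries no excess.

5. Forecast. It gives 13%, 1% and 79%, holding that “the racemization catalyst does not set the rate”. Its conversion lies inside my bracket.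

    partner + free catalyst + left-handed substrate → free catalyst + left-handed product (k = 3.80 × 10⁶ M⁻² h⁻¹)
    partner + free catalyst + right-handed substrate → free catalyst + right-handed product (k = 1.80 × 10⁶ M⁻² h⁻¹)
    left-handed substrate + racemization catalyst ⇌ right-handed substrate + racemization catalyst, rate k3*[racemization catalyst]*[left-handed substrate] forward; the back reaction follows from the equilibrium constant (k = 770 M⁻¹ h⁻¹)
    left-handed product ⇌ right-handed product (k = 2.10 h⁻¹)
    partner + free catalyst → spent catalyst (k = 5.90 M⁻¹ h⁻¹)

The flask gives 21.8%, −0.0512% and 78.6%, so the early excess stands 8.8 percentage points above the forecast. The flask's conversion puts κ at 80.1 mM⁻¹. The neighbouring flask holds 0.0025 mM of free catalyst, a quarter of this charge, over the same time. My κ gives it Θ of 0.202 and so a conversion of 40.2%, and that neighbouring flask gives 40.2%.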